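**Assumption:** the target (5,7,4'-trihydroxy-3,6,8-trimethoxyflavone) has no stereocentre and is achiral, so there is no enantiomer to control. Kaempferol is taken as a commercially available starting material.

## Retrosynthetic overview

1. Target 13 ⇒ dibenzyl ether 12 by global hydrogenolysis of the 7- and 4'-benzyl ethers.
2. 12 ⇒ dibromide 9 by cutting the C6–OMe and C8–OMe bonds, formed together in one pot by copper-mediated double methoxylation (key step).
3. 9 ⇒ 6 by twofold electrophilic C–H bromination of ring A at C6 and C8.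
4. 6 ⇒ kaempferol 1 by site-selective O-alkylation (7,4'-benzyl, then 3-methyl), using the acidity order 7-OH > 4'-OH > 3-OH >> 5-OH.
5. No ring is formed: rings A, C and B are bought intact in kaempferol, and the usual pyrone-forming disconnection (Allan–Robinson or chalcone/Algar–Flynn–Oyamada on a pentaoxygenated acetophenone) is deliberately avoided.

## Route

Step 1
Reactants: 1 kaempferol; 2 benzyl bromide
Product: 4 kaempferol 7,4'-dibenzyl ether, via kaempferol 7-benzyl ether 3 (not isolated)
Conditions: BnBr (2.1 equiv), K2CO3 (2.2 equiv), DMF, 0 °C to rt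
Reagents that add atoms: benzyl bromide, BrCc1ccccc1
Why: Williamson etherification; the 7-OH and then the 4'-OH (both vinylogous acids conjugated to C4=O) are the most acidic and are alkylated before the 3-OH, while the 5-OH is held in a hydrogen bond to the carbonyl; no stereocentre is formed.

Step 2
Reactants: 4 kaempferol 7,4'-dibenzyl ether; 5 iodomethane
Product: 6 kaempferol 7,4'-dibenzyl 3-methyl ether
Conditions: MeI (1.2 equiv), K2CO3 (1.5 equiv), acetone, rt to 40 °C
Reagents that add atoms: iodomethane, CI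
Why: Williamson methylation; of the two remaining hydroxyls the enolic 3-OH is far more acidic and nucleophilic than the chelated 5-OH, so mild carbonate conditions give the 3-methyl ether only.

Step 3
Reactants: 6 kaempferol 7,4'-dibenzyl 3-methyl ether; 7 N-bromosuccinimide
Product: 9 6,8-dibromokaempferol 7,4'-dibenzyl 3-methyl ether, via 6-bromokaempferol 7,4'-dibenzyl 3-methyl ether 8 (not isolated)
Conditions: NBS (2.1 equiv), DMF, 0 °C to rt, dark
Reagents that add atoms: N-bromosuccinimide, O=C1CCC(=O)N1Br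
Why: electrophilic aromatic bromination; C6 and C8 are the only free positions of ring A and are activated by the free 5-OH and the 7-benzyloxy group, whereas ring B is deactivated by conjugation with the pyrone, and working in the dark suppresses benzylic radical bromination.

Step 4
Reactants: 9 6,8-dibromokaempferol 7,4'-dibenzyl 3-methyl ether; 10 sodium methoxide
Product: 12 6,8-dimethoxykaempferol 7,4'-dibenzyl 3-methyl ether, via 8-bromo-6-methoxykaempferol 7,4'-dibenzyl 3-methyl ether 11 (not isolated)
Conditions: NaOMe (8 equiv, 25 wt% in MeOH), CuBr (0.5 equiv), DMF, 110 °C, N2; then 1 M HCl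
Reagents that add atoms: sodium methoxide, C[O-].[Na+]
Why: Ullmann-type copper-mediated methoxylation of aryl bromides, a reaction type established for ortho-oxygenated bromoarenes including 6,8-dibromo-5,7-dioxygenated flavones; the 5-phenoxide formed in the flask binds copper next to C6 and protects the pyrone against ring opening by methoxide, and both C–Br bonds are exchanged in one pot.

Step 5
Reactants: 12 6,8-dimethoxykaempferol 7,4'-dibenzyl 3-methyl ether
Product: 13 5,7,4'-trihydroxy-3,6,8-trimethoxyflavone (target)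
Conditions: H2 (1 atm), Pd/C (10 wt% palladium on carbon), THF/MeOH, rt
Reagents that add atoms: none
Why: catalytic hydrogenolysis of benzyl aryl ethers; the aryl methyl ethers and the fully substituted C2=C3 bond of the flavone are inert under these conditions.

## Compound list

1 | kaempferol, 3,5,7-trihydroxy-2-(4-hydroxyphenyl)-4H-chromen-4-one | O=c1c(O)c(-c2ccc(O)cc2)oc2cc(O)cc(O)c12 | starting material
2 | benzyl bromide | BrCc1ccccc1 | starting material
3 | kaempferol 7-benzyl ether, 7-(benzyloxy)-3,5-dihydroxy-2-(4-hydroxyphenyl)-4H-chromen-4-one | O=c1c(O)c(-c2ccc(O)cc2)oc2cc(OCc3ccccc3)cc(O)c12 | intermediate (not isolated)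
4 | kaempferol 7,4'-dibenzyl ether, 7-(benzyloxy)-2-[4-(benzyloxy)phenyl]-3,5-dihydroxy-4H-chromen-4-one | O=c1c(O)c(-c2ccc(OCc3ccccc3)cc2)oc2cc(OCc3ccccc3)cc(O)c12 | intermediate
5 | iodomethane | CI | starting material
6 | kaempferol 7,4'-dibenzyl 3-methyl ether, 7-(benzyloxy)-2-[4-(benzyloxy)phenyl]-5-hydroxy-3-methoxy-4H-chromen-4-one | COc1c(-c2ccc(OCc3ccccc3)cc2)oc2cc(OCc3ccccc3)cc(O)c2c1=O | intermediate
7 | N-bromosuccinimide | O=C1CCC(=O)N1Br | starting material
8 | 6-bromokaempferol 7,4'-dibenzyl 3-methyl ether, 7-(benzyloxy)-2-[4-(benzyloxy)phenyl]-6-bromo-5-hydroxy-3-methoxy-4H-chromen-4-one | COc1c(-c2ccc(OCc3ccccc3)cc2)oc2cc(OCc3ccccc3)c(Br)c(O)c2c1=O | intermediate (not isolated)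
9 | 6,8-dibromokaempferol 7,4'-dibenzyl 3-methyl ether, 7-(benzyloxy)-2-[4-(benzyloxy)phenyl]-6,8-dibromo-5-hydroxy-3-methoxy-4H-chromen-4-one | COc1c(-c2ccc(OCc3ccccc3)cc2)oc2c(Br)c(OCc3ccccc3)c(Br)c(O)c2c1=O | intermediate
10 | sodium methoxide | C[O-].[Na+] | starting material
11 | 8-bromo-6-methoxykaempferol 7,4'-dibenzyl 3-methyl ether, 7-(benzyloxy)-2-[4-(benzyloxy)phenyl]-8-bromo-5-hydroxy-3,6-dimethoxy-4H-chromen-4-one | COc1c(-c2ccc(OCc3ccccc3)cc2)oc2c(Br)c(OCc3ccccc3)c(OC)c(O)c2c1=O | intermediate (not isolated)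
12 | 6,8-dimethoxykaempferol 7,4'-dibenzyl 3-methyl ether, 7-(benzyloxy)-2-[4-(benzyloxy)phenyl]-5-hydroxy-3,6,8-trimethoxy-4H-chromen-4-one | COc1c(-c2ccc(OCc3ccccc3)cc2)oc2c(OC)c(OCc3ccccc3)c(OC)c(O)c2c1=O | intermediate
13 | 5,7,4'-trihydroxy-3,6,8-trimethoxyflavone, 5,7-dihydroxy-2-(4-hydroxyphenyl)-3,6,8-trimethoxy-4H-chromen-4-one | COc1c(O)c(OC)c2oc(-c3ccc(O)cc3)c(OC)c(=O)c2c1O | target

## Step count and risk

Total step count: 5. Longest linear sequence: 5 steps (1 → 4 → 6 → 9 → 12 → 13).

The three steps most likely to fail: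

**Step 4 (double copper-mediated methoxylation of the hindered dibromide; risks are hydrodebromination and a stalled second exchange).** The fallback sets out from 9 and comes back at 13. Both benzyl ethers of 9 are removed first with BCl3 and pentamethylbenzene in CH2Cl2 at −78 °C. This Lewis-acid debenzylation leaves the C–Br bonds and the methyl ether untouched, whereas hydrogen would cleave the C–Br bonds. It gives 6,8-dibromo-3-O-methylkaempferol F7. This triphenol is then heated as its trisodium salt with NaOMe and CuBr in DMF at 120 °C. Each bromide now sits next to small phenoxide oxygens instead of a benzyloxy group, and the polyphenoxide fully shields the pyrone. Acidification gives 13 directly, with the step count unchanged.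

**Step 1 (site-selective dibenzylation; risk is competing 3-O-benzylation and over-alkylation).** The fallback sets out from 1 and comes back at 4. Kaempferol is peracetylated (Ac2O, pyridine) to kaempferol tetraacetate F1. Heating F1 with benzyl bromide 2, K2CO3 and KI in dry acetone exchanges only the two activated, unchelated aryl acetates at O7 and O4' for benzyl ethers by deacylation–alkylation in the flask. This gives 3,5-di-O-acetyl-7,4'-di-O-benzylkaempferol F2. Methanolysis with K2CO3 in MeOH then frees the 3-OH and 5-OH to deliver 4.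

**Step 3 (twofold bromination; risks are attack on ring B and incomplete second bromination).** The fallback sets out from 6 and comes back at 12. The C8 oxygen is introduced by Elbs persulfate oxidation: 6 in aqueous KOH/pyridine with K2S2O8 is attacked para to the 5-phenoxide to give the potassium 8-sulfate of 6 F3. Warm dilute HCl hydrolyses this to the 5,8-dihydroxy compound F4. One equivalent of MeI with K2CO3 methylates the free 8-OH but not the chelated 5-OH, giving the 8-methoxy compound F5. A single equivalent of NBS can then only brominate C6, giving the 6-bromo-8-methoxy compound F6. One copper-mediated methoxylation (NaOMe, CuBr, DMF) gives 12.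

## Further compounds

F1 | step 1 | kaempferol tetraacetate, 3,5,7-triacetoxy-2-(4-acetoxyphenyl)-4H-chromen-4-one | CC(=O)Oc1ccc(-c2oc3cc(OC(C)=O)cc(OC(C)=O)c3c(=O)c2OC(C)=O)cc1
F2 | step 1 | 3,5-di-O-acetyl-7,4'-di-O-benzylkaempferol | CC(=O)Oc1c(-c2ccc(OCc3ccccc3)cc2)oc2cc(OCc3ccccc3)cc(OC(C)=O)c2c1=O
F3 | step 3 | potassium 8-sulfate of 6, potassium 7-(benzyloxy)-2-[4-(benzyloxy)phenyl]-5-hydroxy-3-methoxy-4-oxo-4H-chromen-8-yl sulfate | COc1c(-c2ccc(OCc3ccccc3)cc2)oc2c(OS(=O)(=O)[O-])c(OCc3ccccc3)cc(O)c2c1=O.[K+]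
F4 | step 3 | 7-(benzyloxy)-2-[4-(benzyloxy)phenyl]-5,8-dihydroxy-3-methoxy-4H-chromen-4-one | COc1c(-c2ccc(OCc3ccccc3)cc2)oc2c(O)c(OCc3ccccc3)cc(O)c2c1=O
F5 | step 3 | 7-(benzyloxy)-2-[4-(benzyloxy)phenyl]-5-hydroxy-3,8-dimethoxy-4H-chromen-4-one | COc1c(-c2ccc(OCc3ccccc3)cc2)oc2c(OC)c(OCc3ccccc3)cc(O)c2c1=O
F6 | step 3 | 7-(benzyloxy)-2-[4-(benzyloxy)phenyl]-6-bromo-5-hydroxy-3,8-dimethoxy-4H-chromen-4-one | COc1c(-c2ccc(OCc3ccccc3)cc2)oc2c(OC)c(OCc3ccccc3)c(Br)c(O)c2c1=O
F7 | step 4 | 6,8-dibromo-3-O-methylkaempferol, 6,8-dibromo-5,7-dihydroxy-2-(4-hydroxyphenyl)-3-methoxy-4H-chromen-4-one | COc1c(-c2ccc(O)cc2)oc2c(Br)c(O)c(Br)c(O)c2c1=O
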